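The target is a 2,2'-bithiophene whose ring B is unsubstituted at C3' and C4' and carries carbon at C5'. Ring B is therefore built on ring A: the S1'–C2' and C4'–C5' bonds are cut, which leads back to a (Z)-β-chloroacrolein on a thiophene ester and a thioglycolate. One base-mediated operation forms both bonds and aromatises ring B, giving a bithiophene with a methyl ester on ring A (the later CH2O arm) and a tert-butyl ester on ring B (exchanged for iodine, then the alkyne). The two acyl groups are introduced separately, so no protecting group is needed.

Key step: step 2

Remark on the chemistry: the target has no stereocentre, so only the Z geometry of the chloroenal has to be set; tert-butyl 2-sulfanylacetate and 3-methylbutanoyl chloride (needed for the isovalerate arm) are taken as purchasable starting materials.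

Step 1
Reactants: 1 methyl 5-acetylthiophene-2-carboxylate
Product: 3 methyl 5-[(1Z)-1-chloro-3-oxoprop-1-en-1-yl]thiophene-2-carboxylate, via chlorovinyl iminium salt 2 (not isolated)
Conditions: POCl3 (3 equiv), DMF, 0 °C → 60 °C; then ice-water
Reagents that add atoms: phosphoryl chloride, O=P(Cl)(Cl)Cl (the chlorine); N,N-dimethylformamide, CN(C)C=O (the formyl carbon); water, O (the aldehyde oxygen)
Why: Vilsmeier–Haack–Arnold chloroformylation: the enol of the methyl ketone is C-formylated by the chloroiminium reagent made from POCl3 and DMF, the ketone oxygen is replaced by chloride, and hydrolysis of iminium salt 2 on quenching should release the aldehyde as the thermodynamically preferred Z isomer (Cl and CHO cis), while the methyl ester on ring A is inert to these conditions.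

Step 2
Reactants: 3 methyl 5-[(1Z)-1-chloro-3-oxoprop-1-en-1-yl]thiophene-2-carboxylate; 4 tert-butyl 2-sulfanylacetate
Product: 7 5'-tert-butyl 5-methyl 2,2'-bithiophene-5,5'-dicarboxylate, via vinyl sulfide 5 (not isolated), via aldol adduct 6 (not isolated)
Conditions: K2CO3 (2.5 equiv), DMF, 0 °C → rt, then 60 °C
Reagents that add atoms: none
Why: Deprotonated 4 attacks C1 of the chloroenal 3 in a conjugate addition and chloride is then lost from the same carbon (vinylic substitution by addition–elimination, Z geometry retained), so that the S1'–C2' bond exists in 5 with sulfur cis to the formyl group. K2CO3 next removes a proton from the SCH2CO2t-Bu group, and the resulting ester enolate closes onto the formyl carbon in a 5-exo-trig (enolexo) aldol addition that creates C4'–C5' in 6, after which E1cB elimination of water makes ring B aromatic. This is the Fiesselmann-type route to thiophene-2-carboxylates from β-chlorovinyl aldehydes and sulfanylacetates, a well-established reaction class. No stereocentre has to be controlled, because the two sp3 carbons of 6 become sp2 on dehydration. The step needs regioselectivity (sulfur to C2', carbon to C4') and tolerance of two esters: the soft thiolate prefers the β-carbon of the chloroenal, the only acidic C–H of 5 lies between sulfur and the ester, and K2CO3 in DMF should neither hydrolyse nor transesterify the methyl and tert-butyl esters. The feature exploited is that ring B carries hydrogen at C3' and C4' and a carboxyl-derived carbon at C5', exactly the pattern this annulation delivers.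

Step 3
Reactants: 7 5'-tert-butyl 5-methyl 2,2'-bithiophene-5,5'-dicarboxylate
Product: 8 5'-(methoxycarbonyl)-2,2'-bithiophene-5-carboxylic acid
Conditions: CF3CO2H, CH2Cl2, rt
Reagents that add atoms: none
Why: Acidolysis of a tert-butyl ester (alkyl–oxygen cleavage through the tert-butyl cation, lost as 2-methylpropene) should free the ring B acid while the methyl ester, which cannot ionise in this way, stays intact.

Step 4
Reactants: 8 5'-(methoxycarbonyl)-2,2'-bithiophene-5-carboxylic acid
Product: 9 methyl 5'-iodo-2,2'-bithiophene-5-carboxylate
Conditions: I2 (3 equiv), K3PO4 (1 equiv), MeCN, 100 °C, sealed vessel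
Reagents that add atoms: iodine, II
Why: Transition-metal-free decarboxylative iodination (ipso-iododecarboxylation) of a heteroaromatic carboxylate by I2: the potassium carboxylate at the electron-rich α-carbon C5' of the bithiophene should be attacked at the ipso position with loss of CO2, both α-positions being blocked so that no C–H iodination competes, and the methyl ester tolerates anhydrous K3PO4.

Step 5
Reactants: 9 methyl 5'-iodo-2,2'-bithiophene-5-carboxylate
Product: 10 (5'-iodo-2,2'-bithiophen-5-yl)methanol
Conditions: i-Bu2AlH (DIBAL-H, 2.5 equiv), CH2Cl2, −78 → 0 °C; aq. potassium sodium tartrate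
Reagents that add atoms: none
Why: Hydride reduction of the ester with an excess of i-Bu2AlH should pass through the aldehyde to the primary alcohol, and the aryl C–I bond is not touched by this reagent at low temperature.

Step 6
Reactants: 10 (5'-iodo-2,2'-bithiophen-5-yl)methanol; 11 3-methylbut-2-enoyl chloride
Product: 12 (5'-iodo-2,2'-bithiophen-5-yl)methyl 3-methylbut-2-enoate
Conditions: pyridine, DMAP (cat.), CH2Cl2, 0 °C
Reagents that add atoms: none
Why: Acylation of the primary alcohol through the N-acylpyridinium ion (nucleophilic catalysis by DMAP) should be fast at 0 °C, and the weak base pyridine keeps γ-deprotonation to the vinylketene, and with it migration of the double bond, to a minimum while the medium stays free of acid that could ionise the thienylmethyl position.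

Step 7
Reactants: 13 but-3-yn-1-ol; 14 3-methylbutanoyl chloride
Product: 15 but-3-yn-1-yl 3-methylbutanoate
Conditions: pyridine, DMAP (cat.), CH2Cl2, 0 °C → rt
Reagents that add atoms: none
Why: Standard acylation of a primary alcohol by an acyl chloride under pyridine and DMAP; the terminal alkyne C–H is not affected.

Step 8
Reactants: 12 (5'-iodo-2,2'-bithiophen-5-yl)methyl 3-methylbut-2-enoate; 15 but-3-yn-1-yl 3-methylbutanoate
Product: 16 [5'-(4-{[3-methylbutanoyl]oxy}but-1-yn-1-yl)-2,2'-bithiophen-5-yl]methyl 3-methylbut-2-enoate
Conditions: Pd(PPh3)2Cl2 (3 mol %), CuI (5 mol %), Et3N, THF, rt, argon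
Reagents that add atoms: none
Why: Sonogashira coupling: zerovalent palladium generated from Pd(PPh3)2Cl2 inserts into the C5'–I bond, the copper acetylide formed from 15 with CuI and Et3N transmetallates, and reductive elimination forms the C(sp2)–C(sp) bond at room temperature, conditions under which both esters and the trisubstituted alkene should survive.

Compound list

1 | methyl 5-acetylthiophene-2-carboxylate | CC(=O)c1ccc(C(=O)OC)s1 | starting material
2 | (2Z)-3-chloro-3-[5-(methoxycarbonyl)thiophen-2-yl]-N,N-dimethylprop-2-en-1-iminium dichlorophosphate | COC(=O)c1ccc(/C(Cl)=C/C=[N+](C)C)s1.[O-]P(=O)(Cl)Cl | intermediate (not isolated)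
3 | methyl 5-[(1Z)-1-chloro-3-oxoprop-1-en-1-yl]thiophene-2-carboxylate | COC(=O)c1ccc(/C(Cl)=C/C=O)s1 | intermediate
4 | tert-butyl 2-sulfanylacetate | CC(C)(C)OC(=O)CS | starting material
5 | methyl 5-[(1Z)-1-[(2-tert-butoxy-2-oxoethyl)sulfanyl]-3-oxoprop-1-en-1-yl]thiophene-2-carboxylate | COC(=O)c1ccc(/C(SCC(=O)OC(C)(C)C)=C/C=O)s1 | intermediate (not isolated)
6 | tert-butyl 3-hydroxy-5-[5-(methoxycarbonyl)thiophen-2-yl]-2,3-dihydrothiophene-2-carboxylate (mixture of diastereomers, both centres lost on dehydration) | COC(=O)c1ccc(C2=CC(O)C(C(=O)OC(C)(C)C)S2)s1 | intermediate (not isolated)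
7 | 5'-tert-butyl 5-methyl 2,2'-bithiophene-5,5'-dicarboxylate | COC(=O)c1ccc(-c2ccc(C(=O)OC(C)(C)C)s2)s1 | intermediate
8 | 5'-(methoxycarbonyl)-2,2'-bithiophene-5-carboxylic acid | COC(=O)c1ccc(-c2ccc(C(=O)O)s2)s1 | intermediate
9 | methyl 5'-iodo-2,2'-bithiophene-5-carboxylate | COC(=O)c1ccc(-c2ccc(I)s2)s1 | intermediate
10 | (5'-iodo-2,2'-bithiophen-5-yl)methanol | OCc1ccc(-c2ccc(I)s2)s1 | intermediate
11 | 3-methylbut-2-enoyl chloride | CC(C)=CC(=O)Cl | starting material
12 | (5'-iodo-2,2'-bithiophen-5-yl)methyl 3-methylbut-2-enoate | CC(C)=CC(=O)OCc1ccc(-c2ccc(I)s2)s1 | intermediate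
13 | but-3-yn-1-ol | C#CCCO | starting material
14 | 3-methylbutanoyl chloride | CC(C)CC(=O)Cl | starting material
15 | but-3-yn-1-yl 3-methylbutanoate | C#CCCOC(=O)CC(C)C | intermediate
16 | [5'-(4-{[3-methylbutanoyl]oxy}but-1-yn-1-yl)-2,2'-bithiophen-5-yl]methyl 3-methylbut-2-enoate | CC(C)=CC(=O)OCc1ccc(-c2ccc(C#CCCOC(=O)CC(C)C)s2)s1 | target

Total step count: 8. Longest linear sequence: 7 steps (steps 1 to 6, then step 8); step 7 prepares the alkyne fragment separately.

Steps most likely to fail

Step 4. The ipso-iodination may stall because the ester on ring A lowers the electron density at C5', and prolonged heating with phosphate could begin to cleave the methyl ester. The fallback sets out from 8 and separates the two events. Protodecarboxylation (Ag2CO3 (10 mol %), AcOH, DMSO, 120 °C) should give methyl 2,2'-bithiophene-5-carboxylate F1. Electrophilic iodination of its only free α-position C5' with N-iodosuccinimide (CHCl3/AcOH, rt) then comes back to the route at 9.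

Step 2. The free thiol may be consumed by air oxidation to the disulfide, or by reversible addition to the aldehyde followed by over-addition, so that chloride displacement at C2' is not clean. The fallback sets out from 3 and reverses the roles of the partners. Na2S·9H2O in DMF at 0 °C should replace chloride to give sodium (1Z)-1-[5-(methoxycarbonyl)thiophen-2-yl]-3-oxoprop-1-ene-1-thiolate F2. S-alkylation with tert-butyl bromoacetate gives vinyl sulfide 5, and K2CO3 at 60 °C closes ring B, which comes back to the route at 7.

Step 6. γ-Deprotonation of the acyl chloride or of the acylpyridinium ion would give a vinylketene, and acylation through it would move the double bond out of conjugation. Traces of HCl could also ionise the electron-rich thienylmethyl position and lead to oligomers. The fallback sets out from 10 and activates the alcohol instead of the acid. Mitsunobu esterification with 3-methylbut-2-enoic acid (PPh3, diisopropyl azodicarboxylate, THF, 0 °C) should give 12 directly, with no new compound on the way.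

Further compounds

F1 | step 4 | methyl 2,2'-bithiophene-5-carboxylate | COC(=O)c1ccc(-c2cccs2)s1
F2 | step 2 | sodium (1Z)-1-[5-(methoxycarbonyl)thiophen-2-yl]-3-oxoprop-1-ene-1-thiolate | COC(=O)c1ccc(/C([S-])=C/C=O)s1.[Na+]
F0 | step 6 | none | none
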